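Ring B is not brought in as an arene but grown on the ether oxygen of ring A. Its substitution pattern (ether carbon C1' flanked by phenol carbon C2' and by C6' carrying CH2OH, H on C3' and C5', CH3 on C4') is that of a 4-aryloxyacetoacetate (C1'–C3') joined to ethyl 2-oxopent-3-enoate (C4'–C6'). One Michael–aldol condensation makes C3'–C4' and C1'=C6' and closes ring B as a cyclohexenone. Decarboxylation, dehydrogenation and ester reduction then finish it. The precursor is a tetrasubstituted ring A allyl salicylate, (S)-silyl ether already set, whose phenol oxygen carries the CH2C(O)CH2CO2allyl chain installed by SN2 alkylation, so no hindered aryl–O–aryl coupling is needed.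

Key step: step 11

Locants: ring A is numbered as the benzoic acid (C1 carboxyl-bearing, C2 OMe, C3 side chain, C6 ether oxygen). In ring B, C1' is the ether carbon, C2' the phenol carbon, C4' bears CH3 and C6' bears CH2OH.

Assumption: commercial 1-propenylmagnesium bromide is an E/Z mixture. This is harmless, because the amine of step 11 equilibrates 17 by reversible conjugate addition and the alkene geometry is erased there, so 17 is drawn as E.

Design remark: the benzylic C–O bond (ortho to OMe, para to the ring A ether oxygen) ionises easily. From compound 6 onward, therefore, no Brønsted acid stronger than formic acid and no hot halogen-based oxidant is used.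

Step 1
Reactants: 1 resorcinol; 2 isovaleryl chloride (3-methylbutanoyl chloride)
Product: 3 1-(2,4-dihydroxyphenyl)-3-methylbutan-1-one
Conditions: AlCl3 (2.5 equiv), 1,2-dichloroethane, 0 °C to 60 °C; ice/aq. HCl
Reagents that add atoms: none
Why: Friedel–Crafts acylation of resorcinol goes to C4, ortho to one hydroxyl and para to the other, and stops after one acyl group because the chelated aryl ketone deactivates the ring.

Step 2
Reactants: 3 1-(2,4-dihydroxyphenyl)-3-methylbutan-1-one
Product: 4 1-[2-hydroxy-4-(methoxymethoxy)phenyl]-3-methylbutan-1-one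
Conditions: MOMCl (1.1 equiv), K2CO3, acetone, 0 °C to rt
Reagents that add atoms: chloromethyl methyl ether (MOMCl), COCCl
Why: Williamson-type O-alkylation under a weak base picks the para hydroxyl, since the ortho hydroxyl is locked in a hydrogen bond to the ketone and is much less nucleophilic.

Step 3
Reactants: 4 1-[2-hydroxy-4-(methoxymethoxy)phenyl]-3-methylbutan-1-one
Product: 5 1-[2-methoxy-4-(methoxymethoxy)phenyl]-3-methylbutan-1-one
Conditions: MeI (1.5 equiv), K2CO3, DMF, 40 °C
Reagents that add atoms: iodomethane, CI
Why: Williamson methylation in a dipolar aprotic solvent with gentle heating overcomes the chelate of the only phenol left, while carbonate is too weak to enolise the ketone for C-methylation.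

Step 4
Reactants: 5 1-[2-methoxy-4-(methoxymethoxy)phenyl]-3-methylbutan-1-one
Product: 6 (1S)-1-[2-methoxy-4-(methoxymethoxy)phenyl]-3-methylbutan-1-ol
Conditions: RuCl2[(R)-xylbinap][(R)-daipen] (0.2 mol %), KOtBu (2 mol %), H2 (8 atm), i-PrOH, rt
Reagents that add atoms: none
Why: Noyori asymmetric hydrogenation of an aryl alkyl ketone: the (R)-diphosphine/(R)-diamine ruthenium hydride distinguishes the flat aryl group from the isobutyl chain in its outer-sphere six-membered transition state and delivers hydride to the Re face, the sense that gives (S)-1-phenylethanol from acetophenone, so the (S)-carbinol centre is set by the catalyst, and the basic medium spares the easily ionised electron-rich benzylic alcohol.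

Step 5
Reactants: 6 (1S)-1-[2-methoxy-4-(methoxymethoxy)phenyl]-3-methylbutan-1-ol
Product: 7 tert-butyl{(1S)-1-[2-methoxy-4-(methoxymethoxy)phenyl]-3-methylbutoxy}dimethylsilane
Conditions: TBSCl (1.5 equiv), imidazole (3 equiv), DMF, rt to 40 °C
Reagents that add atoms: tert-butyldimethylsilyl chloride (TBSCl), CC(C)(C)[Si](C)(C)Cl
Why: Imidazole-promoted silylation of a secondary alcohol takes place at oxygen with retention at carbon and gives an ether that withstands butyllithium, hydride bases, amines and palladium.

Step 6
Reactants: 7 tert-butyl{(1S)-1-[2-methoxy-4-(methoxymethoxy)phenyl]-3-methylbutoxy}dimethylsilane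
Product: 9 allyl 2-methoxy-6-(methoxymethoxy)-3-[(1S)-1-(tert-butyldimethylsilyloxy)-3-methylbutyl]benzoate, via aryllithium 8 (not isolated)
Conditions: n-BuLi (1.2 equiv), THF, 0 °C, 1.5 h; cannulated into ClCO2CH2CH=CH2 (3 equiv), THF, −78 °C
Reagents that add atoms: allyl chloroformate, C=CCOC(=O)Cl
Why: Directed ortho-metalation: the ring carbon between OMe and OMOM (C3 of 7, the later C1 of ring A) is acidified and coordinated by both oxygen groups and is lithiated in preference to C5, and inverse addition of the hindered aryllithium to excess chloroformate stops at the ester.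

Step 7
Reactants: 9 allyl 2-methoxy-6-(methoxymethoxy)-3-[(1S)-1-(tert-butyldimethylsilyloxy)-3-methylbutyl]benzoate
Product: 11 allyl 6-hydroxy-2-methoxy-3-[(1S)-1-(tert-butyldimethylsilyloxy)-3-methylbutyl]benzoate, via aryl trimethylsilyl ether 10 (not isolated)
Conditions: TMSOTf (2 equiv), 2,2'-bipyridyl (3 equiv), MeCN, 0 °C to rt; then H2O, rt
Reagents that add atoms: none
Why: Silyl triflate/2,2'-bipyridyl cleavage of an aromatic MOM ether works in a weakly basic medium, activates only the acetal, hands the phenol over as its labile trimethylsilyl ether and frees it with water, so no Brønsted acid meets the benzylic silyl ether, whose C–O bond would otherwise ionise and racemise.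

Step 8
Reactants: 12 ethyl 4-chloroacetoacetate
Product: 13 allyl 4-chloroacetoacetate (allyl 4-chloro-3-oxobutanoate)
Conditions: allyl alcohol (5 equiv), B(OH)3 (10 mol %), toluene, reflux, EtOH distilled off
Reagents that add atoms: allyl alcohol, C=CCO
Why: Transesterification of a β-keto ester, which runs through its chelated enol (or the acylketene) far faster than with a simple ester, is driven by distilling off ethanol and leaves the primary chloride untouched in the absence of base.

Step 9
Reactants: 11 allyl 6-hydroxy-2-methoxy-3-[(1S)-1-(tert-butyldimethylsilyloxy)-3-methylbutyl]benzoate; 13 allyl 4-chloroacetoacetate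
Product: 14 allyl 6-{[4-(allyloxy)-2,4-dioxobutyl]oxy}-2-methoxy-3-[(1S)-1-(tert-butyldimethylsilyloxy)-3-methylbutyl]benzoate (the allyl 4-aryloxy-3-oxobutanoate)
Conditions: NaH (2.2 equiv), THF/DMF 4:1, 0 °C; 13 (1.2 equiv), NaI (0.1 equiv), rt to 45 °C; AcOH quench, 0 °C
Reagents that add atoms: none
Why: Williamson ether synthesis by SN2 at the primary carbon next to the ketone: the second equivalent of NaH holds 13 and then 14 as their C3' enolates, which curbs self-condensation of 13 and keeps C1' from being deprotonated, so Dieckmann-type closure onto the neighbouring ring A ester is shut off.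

Step 10
Reactants: 15 diethyl oxalate; 16 1-propenylmagnesium bromide
Product: 17 ethyl (E)-2-oxopent-3-enoate
Conditions: 16 (0.5 M in THF) added to 15 (1.5 equiv), Et2O/THF, −78 °C; 1 M HCl at −78 °C; distillation, used fresh
Reagents that add atoms: none
Why: Mono-acylation of a Grignard reagent by diethyl oxalate: the tetrahedral magnesium alkoxide is stable at −78 °C and collapses to the α-keto ester only on quenching, so a second addition is not expected while the oxalate is in excess.

Step 11
Reactants: 14 allyl 6-{[4-(allyloxy)-2,4-dioxobutyl]oxy}-2-methoxy-3-[(1S)-1-(tert-butyldimethylsilyloxy)-3-methylbutyl]benzoate; 17 ethyl (E)-2-oxopent-3-enoate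
Product: 20 allyl 6-{[5-(allyloxycarbonyl)-2-(ethoxycarbonyl)-4-methyl-6-oxocyclohex-1-en-1-yl]oxy}-2-methoxy-3-[(1S)-1-(tert-butyldimethylsilyloxy)-3-methylbutyl]benzoate (mixture at C3' and C4'), via Michael adduct 18 (not isolated), via aldol 19 (not isolated)
Conditions: 17 (1.5 equiv), pyrrolidine (0.2 equiv), AcOH (0.4 equiv), 4 Å MS, toluene, Ar, rt; then 60 °C
Reagents that add atoms: none
Why: Pyrrolidinium acetate activates 17 as its unsaturated iminium ion, the most acidic carbon of 14 (C3', between ketone and ester) adds to C4' to give 18, and the C1'=C2' enol or enamine of 18 then attacks the activated C6' carbonyl to give 19, which loses water by E1cB (or loses the amine when C6' has reacted as its iminium ion) to give the C1'=C6' enone 20. The closest known reaction type is the Robinson-type Michael–aldol condensation of acetoacetates with enones and with β,γ-unsaturated α-keto esters, in which the γ-carbon of the keto ester closes the ring. Ring B closes by a 6-(enolendo)-exo-trig aldol, whereas closure from C3' or C5' would need four-membered rings and closure of the enol oxygen onto C6' is reversible, so only the dehydrating path drains the equilibria. C3' and C4' are formed without control and the mixture is accepted, because C3' is flattened on decarboxylation and C4' on aromatisation, while the remote (S)-carbinol carbon is not touched. The step needs C3' to react before C1' in the Michael addition, which the acidity gap secures, and needs C1' to attack C6' and not the neighbouring ring A ester, which is secured by buffered enamine conditions without free enolate and by the far higher electrophilicity of the α-keto carbonyl. A secondary amine is used because ammonia or a primary amine would divert the 1,5-dicarbonyl array of 18 to a dihydropyridine, and it is kept catalytic and buffered because 20 is a β-aryloxy enoate open to addition–elimination.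

Step 12
Reactants: 20 allyl 6-{[5-(allyloxycarbonyl)-2-(ethoxycarbonyl)-4-methyl-6-oxocyclohex-1-en-1-yl]oxy}-2-methoxy-3-[(1S)-1-(tert-butyldimethylsilyloxy)-3-methylbutyl]benzoate
Product: 21 6-{[2-(ethoxycarbonyl)-4-methyl-6-oxocyclohex-1-en-1-yl]oxy}-2-methoxy-3-[(1S)-1-(tert-butyldimethylsilyloxy)-3-methylbutyl]benzoic acid (mixture at C4')
Conditions: Pd(OAc)2 (5 mol %), PPh3 (20 mol %), HCO2H (5 equiv), Et3N (6 equiv), THF, rt; aq. NaH2PO4
Reagents that add atoms: none
Why: Tsuji–Trost-type deallylation with formate as hydride donor: zerovalent palladium formed in situ ionises both O–allyl bonds (no attack at the hindered ring A carbonyl is needed), propene is released, the β-keto acid at C3' loses CO2 at room temperature, and the non-nucleophilic scavenger is preferred to a secondary amine, which could displace the aryloxy group of the β-aryloxy enoate by addition–elimination.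

Step 13
Reactants: 21 6-{[2-(ethoxycarbonyl)-4-methyl-6-oxocyclohex-1-en-1-yl]oxy}-2-methoxy-3-[(1S)-1-(tert-butyldimethylsilyloxy)-3-methylbutyl]benzoic acid
Product: 23 6-[2-(ethoxycarbonyl)-6-hydroxy-4-methylphenoxy]-2-methoxy-3-[(1S)-1-(tert-butyldimethylsilyloxy)-3-methylbutyl]benzoic acid, via silyl dienol ether 22 (not isolated)
Conditions: TMSOTf (3 equiv), Et3N (5 equiv), CH2Cl2, 0 °C; pentane, filtration, evaporation; Pd(OAc)2 (1.1 equiv), MeCN, rt; aq. NaH2PO4
Reagents that add atoms: none
Why: Saegusa–Ito oxidation: soft enolisation gives the silyloxy diene 22 (either regioisomer serves), divalent palladium forms the oxa-π-allyl complex, β-hydride elimination gives a cyclohexadienone that tautomerises to the phenol and erases C4', and the room-temperature, acid-free conditions spare the benzylic silyl ether that hot halogen- or acid-based aromatisations would endanger.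

Step 14
Reactants: 23 6-[2-(ethoxycarbonyl)-6-hydroxy-4-methylphenoxy]-2-methoxy-3-[(1S)-1-(tert-butyldimethylsilyloxy)-3-methylbutyl]benzoic acid
Product: 24 6-[2-hydroxy-6-(hydroxymethyl)-4-methylphenoxy]-2-methoxy-3-[(1S)-1-(tert-butyldimethylsilyloxy)-3-methylbutyl]benzoic acid
Conditions: LiBH4 (4 equiv), MeOH (4 equiv), Et2O/THF, 0 °C to rt; aq. NaH2PO4 (pH 4–5)
Reagents that add atoms: none
Why: Chemoselective LiBH4 reduction of an ester in the presence of a carboxylic acid: acid and phenol are first turned into lithium salts with loss of H2, the doubly ortho-substituted carboxylate is inert to borohydride (and, as an anion, also keeps ring A from Smiles rearrangement), and only the ethyl ester on C6' is taken down to CH2OH.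

Step 15
Reactants: 24 6-[2-hydroxy-6-(hydroxymethyl)-4-methylphenoxy]-2-methoxy-3-[(1S)-1-(tert-butyldimethylsilyloxy)-3-methylbutyl]benzoic acid
Product: 25 6-[2-hydroxy-6-(hydroxymethyl)-4-methylphenoxy]-3-[(1S)-1-hydroxy-3-methylbutyl]-2-methoxybenzoic acid (CNP0221397.1)
Conditions: TBAF (5 equiv), THF, rt to 40 °C; aq. NaH2PO4 (pH 4–5), EtOAc
Reagents that add atoms: none
Why: Fluoride-driven desilylation attacks silicon and not carbon, so the (S)-carbinol is released with retention under basic conditions, and the mildly acidic buffer of the work-up protonates the carboxylate without ionising the benzylic alcohol.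

Compound list
1 | resorcinol | Oc1cccc(O)c1 | starting material
2 | isovaleryl chloride | CC(C)CC(=O)Cl | starting material
3 | 1-(2,4-dihydroxyphenyl)-3-methylbutan-1-one | CC(C)CC(=O)c1ccc(O)cc1O | intermediate
4 | 1-[2-hydroxy-4-(methoxymethoxy)phenyl]-3-methylbutan-1-one | CC(C)CC(=O)c1ccc(OCOC)cc1O | intermediate
5 | 1-[2-methoxy-4-(methoxymethoxy)phenyl]-3-methylbutan-1-one | COc1c(C(=O)CC(C)C)ccc(OCOC)c1 | intermediate
6 | (1S)-1-[2-methoxy-4-(methoxymethoxy)phenyl]-3-methylbutan-1-ol | COc1c([C@@H](O)CC(C)C)ccc(OCOC)c1 | intermediate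
7 | tert-butyl{(1S)-1-[2-methoxy-4-(methoxymethoxy)phenyl]-3-methylbutoxy}dimethylsilane | COc1c([C@@H](O[Si](C)(C)C(C)(C)C)CC(C)C)ccc(OCOC)c1 | intermediate
8 | aryllithium of 7, lithium on the carbon between OMe and OMOM | COc1c([C@@H](O[Si](C)(C)C(C)(C)C)CC(C)C)ccc(OCOC)c1[Li] | intermediate
9 | allyl 2-methoxy-6-(methoxymethoxy)-3-[(1S)-1-(tert-butyldimethylsilyloxy)-3-methylbutyl]benzoate | COc1c([C@@H](O[Si](C)(C)C(C)(C)C)CC(C)C)ccc(OCOC)c1C(=O)OCC=C | intermediate
10 | allyl 2-methoxy-6-(trimethylsilyloxy)-3-[(1S)-1-(tert-butyldimethylsilyloxy)-3-methylbutyl]benzoate | COc1c([C@@H](O[Si](C)(C)C(C)(C)C)CC(C)C)ccc(O[Si](C)(C)C)c1C(=O)OCC=C | intermediate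
11 | allyl 6-hydroxy-2-methoxy-3-[(1S)-1-(tert-butyldimethylsilyloxy)-3-methylbutyl]benzoate | COc1c([C@@H](O[Si](C)(C)C(C)(C)C)CC(C)C)ccc(O)c1C(=O)OCC=C | intermediate
12 | ethyl 4-chloroacetoacetate | CCOC(=O)CC(=O)CCl | starting material
13 | allyl 4-chloroacetoacetate | C=CCOC(=O)CC(=O)CCl | intermediate
14 | allyl 6-{[4-(allyloxy)-2,4-dioxobutyl]oxy}-2-methoxy-3-[(1S)-1-(tert-butyldimethylsilyloxy)-3-methylbutyl]benzoate | COc1c([C@@H](O[Si](C)(C)C(C)(C)C)CC(C)C)ccc(OCC(=O)CC(=O)OCC=C)c1C(=O)OCC=C | intermediate
15 | diethyl oxalate | CCOC(=O)C(=O)OCC | starting material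
16 | 1-propenylmagnesium bromide (E/Z mixture) | CC=C[Mg]Br | starting material
17 | ethyl (E)-2-oxopent-3-enoate | C/C=C/C(=O)C(=O)OCC | intermediate
18 | Michael adduct, 1-allyl 6-ethyl 2-(aryloxyacetyl)-3-methyl-5-oxohexanedioate on ring A (mixture at C3' and C4') | COc1c([C@@H](O[Si](C)(C)C(C)(C)C)CC(C)C)ccc(OCC(=O)C(C(=O)OCC=C)C(C)CC(=O)C(=O)OCC)c1C(=O)OCC=C | intermediate
19 | aldol, 2-aryloxy-3-hydroxycyclohexanone with OH and CO2Et on C6', CO2allyl on C3', CH3 on C4' (mixture of ring stereoisomers) | COc1c([C@@H](O[Si](C)(C)C(C)(C)C)CC(C)C)ccc(OC2C(=O)C(C(=O)OCC=C)C(C)CC2(O)C(=O)OCC)c1C(=O)OCC=C | intermediate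
20 | allyl 6-{[5-(allyloxycarbonyl)-2-(ethoxycarbonyl)-4-methyl-6-oxocyclohex-1-en-1-yl]oxy}-2-methoxy-3-[(1S)-1-(tert-butyldimethylsilyloxy)-3-methylbutyl]benzoate (mixture at C3' and C4') | COc1c([C@@H](O[Si](C)(C)C(C)(C)C)CC(C)C)ccc(OC2=C(C(=O)OCC)CC(C)C(C(=O)OCC=C)C2=O)c1C(=O)OCC=C | intermediate
21 | 6-{[2-(ethoxycarbonyl)-4-methyl-6-oxocyclohex-1-en-1-yl]oxy}-2-methoxy-3-[(1S)-1-(tert-butyldimethylsilyloxy)-3-methylbutyl]benzoic acid (mixture at C4') | COc1c([C@@H](O[Si](C)(C)C(C)(C)C)CC(C)C)ccc(OC2=C(C(=O)OCC)CC(C)CC2=O)c1C(=O)O | intermediate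
22 | trimethylsilyl 6-{[2-(ethoxycarbonyl)-4-methyl-6-(trimethylsilyloxy)cyclohexa-1,5-dien-1-yl]oxy}-2-methoxy-3-[(1S)-1-(tert-butyldimethylsilyloxy)-3-methylbutyl]benzoate | COc1c([C@@H](O[Si](C)(C)C(C)(C)C)CC(C)C)ccc(OC2=C(C(=O)OCC)CC(C)C=C2O[Si](C)(C)C)c1C(=O)O[Si](C)(C)C | intermediate
23 | 6-[2-(ethoxycarbonyl)-6-hydroxy-4-methylphenoxy]-2-methoxy-3-[(1S)-1-(tert-butyldimethylsilyloxy)-3-methylbutyl]benzoic acid | COc1c([C@@H](O[Si](C)(C)C(C)(C)C)CC(C)C)ccc(Oc2c(O)cc(C)cc2C(=O)OCC)c1C(=O)O | intermediate
24 | 6-[2-hydroxy-6-(hydroxymethyl)-4-methylphenoxy]-2-methoxy-3-[(1S)-1-(tert-butyldimethylsilyloxy)-3-methylbutyl]benzoic acid | COc1c([C@@H](O[Si](C)(C)C(C)(C)C)CC(C)C)ccc(Oc2c(O)cc(C)cc2CO)c1C(=O)O | intermediate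
25 | 6-[2-hydroxy-6-(hydroxymethyl)-4-methylphenoxy]-3-[(1S)-1-hydroxy-3-methylbutyl]-2-methoxybenzoic acid (CNP0221397.1) | COc1c([C@@H](O)CC(C)C)ccc(Oc2c(O)cc(C)cc2CO)c1C(=O)O | target

Total step count: 15. Longest linear sequence: 13 steps (steps 1–7, 9, 11–15). Steps 8 and 10 are one-step side branches.

Steps most likely to fail

1. Step 11 (annulation).
- What may go wrong: the Michael adduct may rest in its oxygen-closed form while dehydration lags. Retro-Michael cleavage, loss of the ring A phenol by amine addition–elimination, or Claisen-type closure onto the ring A ester would then erode the material.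
- Fallback: the annulation is split, and the decarboxylation is moved ahead of the ring closure. Starting from 14 and 17, only the Michael addition is run (Et3N, 0.1 equiv, CH2Cl2, 0 °C) and 18 is isolated.
- Both allyl groups are then removed under the conditions of step 12. After loss of CO2 this gives the ethyl 7-aryloxy-4-methyl-2,6-dioxoheptanoate with ring A as the free benzoic acid F1.
- F1 can no longer revert by retro-Michael reaction, has no β-keto ester enol to trap C6' through oxygen, and carries an unreactive carboxylate on ring A. True enolate conditions therefore become permissible (DBU, 2.2 equiv, THF, rt).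
- C1' is the only carbon that can reach C6' in a six-membered ring. The hydroxy ketone ethyl 2-aryloxy-1-hydroxy-5-methyl-3-oxocyclohexanecarboxylate F2 should dehydrate by E1cB, and the route is rejoined at 21.

2. Step 9 (O-alkylation).
- What may go wrong: SN2 attack of the hindered, hydrogen-bonded phenoxide on the enolised chloride may be slow, leaving room for proton shuffling and self-condensation of the alkylating agent.
- Fallback: the acidic β-keto ester is masked during the alkylation. Commercial 2,2,6-trimethyl-1,3-dioxin-4-one is chlorinated at its methyl group (LDA, THF, −78 °C; C2Cl6) to 6-(chloromethyl)-2,2-dimethyl-1,3-dioxin-4-one F3.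
- Starting from 11, alkylation with F3 (K2CO3, DMF, rt) gives the 6-(aryloxymethyl)-2,2-dimethyl-1,3-dioxin-4-one F4.
- Heating F4 with allyl alcohol (3 equiv, toluene, 110 °C) releases the aryloxyacetylketene F5 by retro-[4+2] cleavage. Allyl alcohol traps F5, and the route is rejoined at 14.

3. Step 13 (aromatisation).
- What may go wrong: enol silylation of the hindered α-aryloxy enone may be incomplete, the silyl dienol ether may hydrolyse back, or β-hydride elimination may be slow.
- Fallback: decarboxylation and dehydrogenation are merged, bypassing 21 and 22. Starting from 20, Pd(OAc)2 (10 mol %) and 1,2-bis(diphenylphosphino)ethane (10 mol %) in refluxing MeCN bring about the known decarboxylation–dehydrogenation of allyl β-keto esters.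
- The palladium enolate left after loss of CO2 eliminates hydride from C4', the allyl group leaves as propene, and the dienone tautomerises. This gives allyl 6-[2-(ethoxycarbonyl)-6-hydroxy-4-methylphenoxy]-2-methoxy-3-[(1S)-1-(tert-butyldimethylsilyloxy)-3-methylbutyl]benzoate F6.
- The conditions of step 12 then cleave the ring A allyl ester, together with any allyl group transferred to the phenol, and the route is rejoined at 23.

Further compounds
F1 | step 11 | 6-[(7-ethoxy-4-methyl-2,6,7-trioxoheptyl)oxy]-2-methoxy-3-[(1S)-1-(tert-butyldimethylsilyloxy)-3-methylbutyl]benzoic acid (mixture at C4') | COc1c([C@@H](O[Si](C)(C)C(C)(C)C)CC(C)C)ccc(OCC(=O)CC(C)CC(=O)C(=O)OCC)c1C(=O)O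
F2 | step 11 | 6-{[2-(ethoxycarbonyl)-2-hydroxy-4-methyl-6-oxocyclohexyl]oxy}-2-methoxy-3-[(1S)-1-(tert-butyldimethylsilyloxy)-3-methylbutyl]benzoic acid (mixture of ring stereoisomers) | COc1c([C@@H](O[Si](C)(C)C(C)(C)C)CC(C)C)ccc(OC2C(=O)CC(C)CC2(O)C(=O)OCC)c1C(=O)O
F3 | step 9 | 6-(chloromethyl)-2,2-dimethyl-4H-1,3-dioxin-4-one | CC1(C)OC(=O)C=C(CCl)O1
F4 | step 9 | allyl 6-[(2,2-dimethyl-4-oxo-4H-1,3-dioxin-6-yl)methoxy]-2-methoxy-3-[(1S)-1-(tert-butyldimethylsilyloxy)-3-methylbutyl]benzoate | COc1c([C@@H](O[Si](C)(C)C(C)(C)C)CC(C)C)ccc(OCC2=CC(=O)OC(C)(C)O2)c1C(=O)OCC=C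
F5 | step 9 | allyl 6-[(2,4-dioxobut-3-en-1-yl)oxy]-2-methoxy-3-[(1S)-1-(tert-butyldimethylsilyloxy)-3-methylbutyl]benzoate (acylketene) | COc1c([C@@H](O[Si](C)(C)C(C)(C)C)CC(C)C)ccc(OCC(=O)C=C=O)c1C(=O)OCC=C
F6 | step 13 | allyl 6-[2-(ethoxycarbonyl)-6-hydroxy-4-methylphenoxy]-2-methoxy-3-[(1S)-1-(tert-butyldimethylsilyloxy)-3-methylbutyl]benzoate | COc1c([C@@H](O[Si](C)(C)C(C)(C)C)CC(C)C)ccc(Oc2c(O)cc(C)cc2C(=O)OCC)c1C(=O)OCC=C
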